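The runs come from a simulation for substances that don't exist; the scatter is artificial.

Target is the product you want from this flask, the dawn flask, and it grows far more slowly than starting material falls.

| setting | dawn | flask |
|---|---|---|
| starting material | 0.050 M | 0.050 M |
| reagent | 1.05 equiv | 1.05 equiv |
| free catalyst | 2.5 mol% | 2.5 mol% |
| remark | the very flask that is asked about, followed so far |  |

dawn run (percent of the starting material charged)

| time / min | target / % | starting material / % |
|---|---|---|
| 0.417 | 0.2 | 90.9 |
| 0.833 | 1.3 | 83.8 |
| 1.33 | 1.2 | 75.8 |
| 1.50 | 1.8 | 73.7 |
| 2.00 | 1.9 | 68.3 |
| 2.50 | 3.2 | 62.8 |

(standard deviation of a reading: 0.3 percentage points)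

1. apparent order in free catalyst when 50 % of the starting material are converted (percent change of the rate of making target for one percent more free catalyst charged)
2. factor on the rate of making target when 50 % of the starting material are converted if reagent is charged twice over

Read the last row first. At 2.50 min, starting material stands at 62.8 % and target at 3.2 %. The target share in that row is 8.60 %: the target found per starting material lost, both as percent of the charge.

Now read the first row. Its share is 2.20 %, but that target reading of 0.2 % has a scatter of 0.3 percentage points, so the rise in share is a weak sign of a lag.

Then add up the last row. A part of 34.0 % of the charge appears in neither column. This unseen part is larger than target, but its size does not say where it stands: on the way to target, or in a side product.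

No earlier run changes free catalyst or reagent, so both answers are guesses. My own commitment is narrower: the target share keeps rising in the dawn flask.

The forecast gives 0.9 for the order in free catalyst and 1.4 for the factor with doubled reagent. Its ground for the order is this: “A catalysed step probably makes target, so the order in catalyst is near 1.”

The dawn flask gives an order of 1.6 and a factor of 1.21.

    starting material + free catalyst → free catalyst + open intermediate (k = 3.20 L mol⁻¹ s⁻¹)
    free catalyst + open intermediate ⇌ catalyst intermediate (K = 48.0 L mol⁻¹, k = 6.20 L mol⁻¹ s⁻¹)
    reagent + catalyst intermediate → free catalyst + target (k = 1.10 L mol⁻¹ s⁻¹)
    2 reagent → self-condensation product (k = 0.0720 L mol⁻¹ s⁻¹)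

At 5.00 min, the self-condensation product stands at 0.0174 M, which has taken 66.3 % of the reagent charged, and 27.6 % of the reagent is left. The target share at that time is 11.9 %. At 50.0 min, with reagent down to 0.830 %, the target share is 20.0 %.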